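Readings and results are calculated for an exercise; scatter was added.

- teal: free monomer 20 mM; transfer agent 0.20 mM; protic impurity 0.40 mM; initiator 0.20 mM; the very flask that is asked about, followed so far
- flask: free monomer 20 mM; transfer agent 0.200 mM; protic impurity 0.400 mM; initiator 0.20 mM; time 10 d

teal run (percent of the free monomer charged)

| time / d | monomer in chains / % | free monomer / % |
|---|---|---|
| 0.625 | 14 | 82 |
| 1.25 | 29 | 70 |
| 2.08 | 44 | 55 |
| 2.50 | 46 | 55 |
| 3.00 | 49 | 48 |
| 4.00 | 56 | 45 |

(standard deviation of a reading: 2 percentage points)

- average number of monomer units in a chain (chains begun, living or dead) at 10 d
- part of the free monomer that has reacted at 10 d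

- the average divides the monomer in chains by the number of chains begun, living and dead together
- the numbers in the tables scatter by 2 percentage points (one standard deviation)
- the earlier runs do not show the number of chains; that part of a forecast is a guess

A share that fades by a fixed fraction each day adds up to a finite sum, today's share divided by the fade, so dividing one rate by the other removes time. In the teal run, which is this flask followed so far, the share is the pseudo-first-order rate of free monomer loss. From the charge to 1.25 d it reads 0.285 d⁻¹, and from 2.50 d to 4.00 d it reads 0.134 d⁻¹. Between the window centres that is a fade of 0.289 d⁻¹, a reading that carries the scatter. The rate carried back to the charge, divided by the fade, gives 1.18: this is the reach, the natural logarithm of the charge over the free monomer finally left. So this reckoning puts the floor of free monomer at 30.6 % of the charge.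

The ledger for the flask at 10 d, reckoned here, has three entries. Free monomer left is 32.7 %. The protic impurity takes 2.00 %, if each unit quenches one free monomer. Monomer in chains takes the remaining 65.3 %. That makes 67.3 % reacted. The readings show no number of chains, so this reckoning gives no dp.

The forecast gives 67 % reacted and a dp of 35, with chains guessed: “about 0.38 mM seems reasonable”.

The flask gives 67.6 % reacted and a dp of 240.

    living end + transfer agent → dead chain (kL = 0.0237 M⁻¹ s⁻¹)
    free monomer + living end → monomer in chains + living end, rate k2*[living end]*[free monomer] (k = 0.0860 M⁻¹ s⁻¹)
    free monomer + initiator → living end + monomer in chains (k = 0.00164 M⁻¹ s⁻¹)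
    2 initiator → spent initiator (k = 0.635 M⁻¹ s⁻¹)
    protic impurity + free monomer → quenched substrate (k = 0.384 M⁻¹ s⁻¹)

Chains begun in the flask, living end plus dead chain, come to 0.0547 mM at 10.0 d, while spent initiator holds 0.145 mM of the 0.20 mM of initiator charged. Left until 100 d, the flask holds 30.7 % free monomer; the reckoned floor, which carries the scatter of the readings, stood at 30.6 %. A neighbouring flask was charged with 0.34 mM of transfer agent. With the starting rate held and the fade scaled by that charge, as the first step of the scheme writes it, the reach becomes 0.697, a reckoned floor of 49.8 % free monomer. At 10.0 d that neighbour holds 51.8 % free monomer and has a dp of 169.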